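**Plan**
Numbering: ring C1 (bears C7H2OH), C2 (C=O), C3 (epoxyangelate), C4 (isopropyl), C5 (angelate), C6 (=CH); sugar atoms are s-C1 to s-C6.
Cuts, in order: the ester C–O bonds at C3 and C5, C1–C7 (Morita–Baylis–Hillman), the ring bond C1–C6 (Ferrier carbocyclization), and the exocyclic C=C at C4 (Wittig on a 3-ulose).
Enabling feature: the O–C(iPr)–O triad C5–C4–C3 beside the enone C2(=O)–C1=C6 of the single six-membered ring is s-C2–s-C3–s-C4 of a 3-C-isopropyl hexopyranoside; its enol-ether carbons s-C5/s-C6 become C2/C1 and its anomeric carbon becomes C6.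
Forward: branched pyranoside, then hex-5-enopyranoside, then the only ring closes in the mercury-mediated carbocyclization, then enone, hydroxymethylation, angelate, epoxyangelate (acid made separately from angelic acid) and desilylation.
Stereochemistry: C3 is C4 of D-glucose; C5 comes from trans-diaxial epoxide opening; C4 from hydroxyl-directed hydrogenation; the epoxide from Sharpless epoxidation with L-(+)-diethyl tartrate; the Z alkene from angelic acid.

Key step: step 9

Remark: the manno-type 3-ulose is entered from the glucose-derived allo-epoxide 1, assumed purchasable, because its ring opening fixes the s-C2 oxygen and its protecting group in one step; the new carbinol of the carbocyclization is drawn as the epimer normally favoured, and either epimer serves.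

Step 1
Reactants: 1 methyl 2,3-anhydro-4,6-O-[(R)-benzylidene]-α-D-allopyranoside
Product: 2 methyl 4,6-O-[(R)-benzylidene]-2-O-(4-methoxybenzyl)-α-D-altropyranoside
Conditions: 4-MeOC6H4CH2OH, NaH, DMF, 100 °C
Reagents that add atoms: 4-methoxybenzyl alcohol, COc1ccc(CO)cc1
Why: Alkoxide opening of the epoxide on this locked trans-fused bicycle should follow the Fürst–Plattner rule, so the nucleophile enters trans-diaxially at s-C2 from the β-face, which sets the future C5–O configuration, installs its PMB group and leaves the axial 3-OH free.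

Step 2
Reactants: 2 methyl 4,6-O-[(R)-benzylidene]-2-O-(4-methoxybenzyl)-α-D-altropyranoside
Product: 3 methyl 4,6-O-[(R)-benzylidene]-2-O-(4-methoxybenzyl)-α-D-arabino-hexopyranosid-3-ulose
Conditions: Dess–Martin periodinane, CH2Cl2, rt
Reagents that add atoms: none
Why: Dess–Martin oxidation of the axial secondary alcohol should give the 3-ulose under non-basic conditions that do not epimerise the α-alkoxy centre s-C2.

Step 3
Reactants: 3 methyl 4,6-O-[(R)-benzylidene]-2-O-(4-methoxybenzyl)-α-D-arabino-hexopyranosid-3-ulose; 4 isopropyltriphenylphosphonium iodide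
Product: 6 methyl 4,6-O-[(R)-benzylidene]-3-deoxy-2-O-(4-methoxybenzyl)-3-C-(propan-2-ylidene)-α-D-arabino-hexopyranoside, via isopropylidenetriphenylphosphorane 5 (not isolated)
Conditions: 4, n-BuLi, THF, 0 °C; then 3, 0 °C → reflux
Reagents that add atoms: none
Why: Wittig olefination with the non-stabilised ylide should bring in the three isopropyl carbons as an exocyclic tetrasubstituted alkene, the ylide being used in excess and added cold to limit enolisation of the ketone.

Step 4
Reactants: 6 methyl 4,6-O-[(R)-benzylidene]-3-deoxy-2-O-(4-methoxybenzyl)-3-C-(propan-2-ylidene)-α-D-arabino-hexopyranoside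
Product: 7 methyl 3-deoxy-2-O-(4-methoxybenzyl)-3-C-(propan-2-ylidene)-α-D-arabino-hexopyranoside
Conditions: AcOH/H2O (4:1), 50 °C
Reagents that add atoms: none
Why: Mild acid hydrolysis of the benzylidene acetal should free the 4,6-diol while the methyl glycoside and the PMB ether survive, which exposes the allylic 4-OH that steers the next step.

Step 5
Reactants: 7 methyl 3-deoxy-2-O-(4-methoxybenzyl)-3-C-(propan-2-ylidene)-α-D-arabino-hexopyranoside
Product: 8 methyl 3-deoxy-3-C-isopropyl-2-O-(4-methoxybenzyl)-α-D-mannopyranoside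
Conditions: [Ir(cod)(PCy3)(py)]PF6 (cat.), H2 (1 atm), CH2Cl2, rt
Reagents that add atoms: none
Why: Hydroxyl-directed hydrogenation with the cationic iridium catalyst should deliver hydrogen to the alkene face on which the allylic 4-OH lies (α), the other face being shielded by the axial PMB ether, so s-C3 gains H cis to O4 and isopropyl ends cis to O2 and trans to O4, as in the trans products known from 2-alkylidenecyclohexanols.

Step 6
Reactants: 8 methyl 3-deoxy-3-C-isopropyl-2-O-(4-methoxybenzyl)-α-D-mannopyranoside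
Product: 9 methyl 3,6-dideoxy-6-iodo-3-C-isopropyl-2-O-(4-methoxybenzyl)-α-D-mannopyranoside
Conditions: I2, PPh3, imidazole, toluene, 70 °C
Reagents that add atoms: iodine, II
Why: Garegg–Samuelsson (Appel-type) iodination should be selective for the primary 6-OH over the hindered secondary 4-OH.

Step 7
Reactants: 9 methyl 3,6-dideoxy-6-iodo-3-C-isopropyl-2-O-(4-methoxybenzyl)-α-D-mannopyranoside
Product: 10 methyl 3,6-dideoxy-6-iodo-3-C-isopropyl-2-O-(4-methoxybenzyl)-4-O-(triethylsilyl)-α-D-mannopyranoside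
Conditions: TESOTf, 2,6-lutidine, CH2Cl2, −78 → 0 °C
Reagents that add atoms: triethylsilyl trifluoromethanesulfonate, CC[Si](CC)(CC)OS(=O)(=O)C(F)(F)F
Why: Silylation with the silyl triflate should cap the hindered 4-OH as a TES ether, chosen because it is orthogonal to PMB and can later be cleaved in the presence of a primary TBDPS ether.

Step 8
Reactants: 10 methyl 3,6-dideoxy-6-iodo-3-C-isopropyl-2-O-(4-methoxybenzyl)-4-O-(triethylsilyl)-α-D-mannopyranoside
Product: 11 methyl 3,6-dideoxy-3-C-isopropyl-2-O-(4-methoxybenzyl)-4-O-(triethylsilyl)-α-D-lyxo-hex-5-enopyranoside (manno configuration at s-C2 to s-C4)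
Conditions: t-BuOK, THF, 0 °C
Reagents that add atoms: none
Why: E2 dehydrohalogenation of the primary iodide, whose only β-hydrogen is H5, should give the exocyclic enol ether, the standard entry to hex-5-enopyranosides.

Step 9
Reactants: 11 methyl 3,6-dideoxy-3-C-isopropyl-2-O-(4-methoxybenzyl)-4-O-(triethylsilyl)-α-D-lyxo-hex-5-enopyranoside
Product: 13 (2S,3R,4S,5S)-5-hydroxy-3-isopropyl-4-[(4-methoxybenzyl)oxy]-2-[(triethylsilyl)oxy]cyclohexan-1-one, via acyclic 6-mercurio-5-keto aldehyde 12 (not isolated)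
Conditions: Hg(OCOCF3)2 (cat., divalent mercury), acetone/H2O (2:1), rt
Reagents that add atoms: water, O
Why: Markovnikov hydroxymercuration of the exocyclic enol ether (mercury on s-C6, oxygen on s-C5) followed by ring opening with loss of methanol should unveil keto aldehyde 12, whose α-mercurio ketone behaves as a mercury enolate. Intramolecular aldol addition of that enolate carbon (the future C1) to the aldehyde (the future C6) forms the C1–C6 bond and the only ring of the target; the closest known reaction type is the mercury-mediated Ferrier carbocyclization of 6-deoxyhex-5-enopyranosides. The closure is a 6-(enolendo)-exo-trig aldol through a chair in which isopropyl and the silyl ether are equatorial. The one new stereocentre, the C6 carbinol, is set by that chair and is expected mainly axial (trans to the PMB ether and to isopropyl), but it is destroyed in step 10, so no control is required. The step needs chemoselectivity for the enol ether and retention of the C3–C4–C5 triad: the enol ether is by far the most electron-rich π system, the triad sits on s-C2 to s-C4 away from both reacting termini, and the carbon β to both carbonyl groups of 12 carries isopropyl, not oxygen, so no alkoxide can be lost by enolisation.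

Step 10
Reactants: 13 (2S,3R,4S,5S)-5-hydroxy-3-isopropyl-4-[(4-methoxybenzyl)oxy]-2-[(triethylsilyl)oxy]cyclohexan-1-one
Product: 15 (4R,5R,6S)-5-isopropyl-4-[(4-methoxybenzyl)oxy]-6-[(triethylsilyl)oxy]cyclohex-2-en-1-one, via 5-O-mesylate 14 (not isolated)
Conditions: MsCl, Et3N, CH2Cl2, 0 °C → rt
Reagents that add atoms: none
Why: Mesylation of the β-hydroxy ketone and E1cB elimination in the same flask should give the conjugated enone, erasing the carbinol centre so that both epimers of 13 converge.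

Step 11
Reactants: 15 (4R,5R,6S)-5-isopropyl-4-[(4-methoxybenzyl)oxy]-6-[(triethylsilyl)oxy]cyclohex-2-en-1-one; 16 formaldehyde
Product: 17 (4R,5R,6S)-2-(hydroxymethyl)-5-isopropyl-4-[(4-methoxybenzyl)oxy]-6-[(triethylsilyl)oxy]cyclohex-2-en-1-one
Conditions: 37% aq. HCHO, DMAP (cat.), THF, rt
Reagents that add atoms: none
Why: In this Morita–Baylis–Hillman reaction DMAP should add reversibly to the unsubstituted β-carbon C6, the enolate should attack formaldehyde at C1 and loss of DMAP should restore the enone with the C7 hydroxymethyl group, as known for 4-oxygenated cyclohexenones.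

Step 12
Reactants: 17 (4R,5R,6S)-2-(hydroxymethyl)-5-isopropyl-4-[(4-methoxybenzyl)oxy]-6-[(triethylsilyl)oxy]cyclohex-2-en-1-one
Product: 18 (4R,5R,6S)-2-{[(tert-butyldiphenylsilyl)oxy]methyl}-5-isopropyl-4-[(4-methoxybenzyl)oxy]-6-[(triethylsilyl)oxy]cyclohex-2-en-1-one
Conditions: TBDPSCl, imidazole, CH2Cl2, 0 °C → rt
Reagents that add atoms: tert-butyl(chloro)diphenylsilane, CC(C)(C)[Si](Cl)(c1ccccc1)c1ccccc1
Why: Standard silylation of the only free (primary allylic) hydroxyl masks C7–OH through both acylations, TBDPS being stable to DDQ and to the mild fluoride treatment that removes TES.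

Step 13
Reactants: 18 (4R,5R,6S)-2-{[(tert-butyldiphenylsilyl)oxy]methyl}-5-isopropyl-4-[(4-methoxybenzyl)oxy]-6-[(triethylsilyl)oxy]cyclohex-2-en-1-one
Product: 19 (4R,5R,6S)-2-{[(tert-butyldiphenylsilyl)oxy]methyl}-4-hydroxy-5-isopropyl-6-[(triethylsilyl)oxy]cyclohex-2-en-1-one
Conditions: DDQ, CH2Cl2/pH 7 buffer, 0 °C → rt
Reagents that add atoms: none
Why: Oxidative PMB cleavage by DDQ (benzylic hydride abstraction, then hydrolysis) should free C5–OH without touching the silyl ethers or the electron-poor enone.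

Step 14
Reactants: 19 (4R,5R,6S)-2-{[(tert-butyldiphenylsilyl)oxy]methyl}-4-hydroxy-5-isopropyl-6-[(triethylsilyl)oxy]cyclohex-2-en-1-one; 20 angelic acid
Product: 22 (4R,5R,6S)-2-{[(tert-butyldiphenylsilyl)oxy]methyl}-5-isopropyl-4-{[(Z)-2-methylbut-2-enoyl]oxy}-6-[(triethylsilyl)oxy]cyclohex-2-en-1-one, via angelic 2,4,6-trichlorobenzoic anhydride 21 (not isolated)
Conditions: 20, 2,4,6-Cl3C6H2COCl, Et3N, toluene, rt; then 19, 80 °C
Reagents that add atoms: none
Why: Yamaguchi-type esterification through the preformed mixed anhydride without DMAP is the established way to acylate hindered secondary alcohols with angelic acid while keeping the Z geometry.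

Step 15
Reactants: 22 (4R,5R,6S)-2-{[(tert-butyldiphenylsilyl)oxy]methyl}-5-isopropyl-4-{[(Z)-2-methylbut-2-enoyl]oxy}-6-[(triethylsilyl)oxy]cyclohex-2-en-1-one
Product: 23 (4R,5S,6S)-2-{[(tert-butyldiphenylsilyl)oxy]methyl}-6-hydroxy-5-isopropyl-4-{[(Z)-2-methylbut-2-enoyl]oxy}cyclohex-2-en-1-one
Conditions: HF·pyridine, pyridine, THF, 0 °C
Reagents that add atoms: none
Why: Selective fluoride desilylation should remove the secondary TES ether far faster than the primary TBDPS ether and leave the angelate untouched (the 5-descriptor changes only because the priorities change).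

Step 16
Reactants: 20 angelic acid
Product: 24 (Z)-2-methylbut-2-en-1-ol
Conditions: LiAlH4, Et2O, 0 °C → rt
Reagents that add atoms: none
Why: Hydride reduction of the carboxylic acid should give the allylic alcohol without reducing or isomerising the trisubstituted Z alkene.

Step 17
Reactants: 24 (Z)-2-methylbut-2-en-1-ol
Product: 25 [(2S,3R)-2,3-dimethyloxiran-2-yl]methanol
Conditions: Ti(OiPr)4 (cat.), L-(+)-diethyl tartrate (cat.), t-BuOOH, 4 Å molecular sieves, CH2Cl2, −20 °C
Reagents that add atoms: tert-butyl hydroperoxide, CC(C)(C)OO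
Why: In the Sharpless asymmetric epoxidation the titanium complex of L-(+)-diethyl tartrate should deliver oxygen to the alkene face that gives the (2S) epoxy alcohol, and syn addition to the Z alkene then fixes C3 as R.

Step 18
Reactants: 25 [(2S,3R)-2,3-dimethyloxiran-2-yl]methanol
Product: 26 (2R,3R)-2,3-dimethyloxirane-2-carboxylic acid
Conditions: RuCl3·xH2O (cat.), NaIO4, MeCN/CCl4/H2O, rt
Reagents that add atoms: water, O
Why: Oxidation by RuO4 generated in situ is the standard conversion of 2,3-epoxy alcohols into glycidic acids and should leave the epoxide and both stereocentres intact (the 2-descriptor changes only because the priorities change).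

Step 19
Reactants: 23 (4R,5S,6S)-2-{[(tert-butyldiphenylsilyl)oxy]methyl}-6-hydroxy-5-isopropyl-4-{[(Z)-2-methylbut-2-enoyl]oxy}cyclohex-2-en-1-one; 26 (2R,3R)-2,3-dimethyloxirane-2-carboxylic acid
Product: 28 (1S,2R,3R)-5-{[(tert-butyldiphenylsilyl)oxy]methyl}-2-isopropyl-3-{[(Z)-2-methylbut-2-enoyl]oxy}-6-oxocyclohex-4-en-1-yl (2R,3R)-2,3-dimethyloxirane-2-carboxylate, via epoxyangelic 2,4,6-trichlorobenzoic anhydride 27 (not isolated)
Conditions: 26, 2,4,6-Cl3C6H2COCl, Et3N, THF, rt; then 23, DMAP, toluene, rt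
Reagents that add atoms: none
Why: Yamaguchi esterification with DMAP should acylate the hindered α-ketol C3–OH at room temperature, the acid having no position that can epimerise or isomerise.

Step 20
Reactants: 28 (1S,2R,3R)-5-{[(tert-butyldiphenylsilyl)oxy]methyl}-2-isopropyl-3-{[(Z)-2-methylbut-2-enoyl]oxy}-6-oxocyclohex-4-en-1-yl (2R,3R)-2,3-dimethyloxirane-2-carboxylate
Product: 29 (1S,2R,3R)-5-(hydroxymethyl)-2-isopropyl-3-{[(Z)-2-methylbut-2-enoyl]oxy}-6-oxocyclohex-4-en-1-yl (2R,3R)-2,3-dimethyloxirane-2-carboxylate (CNP0293054.1)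
Conditions: HF·pyridine, pyridine, THF, 0 °C → rt
Reagents that add atoms: none
Why: Fluoride desilylation with pyridine-buffered HF·pyridine should remove the primary TBDPS ether under conditions tolerated by the epoxide, both esters and the enone, releasing the target.

**Compound list**
1 | methyl 2,3-anhydro-4,6-O-[(R)-benzylidene]-α-D-allopyranoside | CO[C@H]1O[C@@H]2CO[C@@H](c3ccccc3)O[C@H]2[C@H]4O[C@@H]14 | starting material
2 | methyl 4,6-O-[(R)-benzylidene]-2-O-(4-methoxybenzyl)-α-D-altropyranoside | CO[C@H]1O[C@@H]2CO[C@@H](c3ccccc3)O[C@H]2[C@@H](O)[C@@H]1OCc1ccc(OC)cc1 | intermediate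
3 | methyl 4,6-O-[(R)-benzylidene]-2-O-(4-methoxybenzyl)-α-D-arabino-hexopyranosid-3-ulose | CO[C@H]1O[C@@H]2CO[C@@H](c3ccccc3)O[C@H]2C(=O)[C@@H]1OCc1ccc(OC)cc1 | intermediate
4 | isopropyltriphenylphosphonium iodide | CC(C)[P+](c1ccccc1)(c1ccccc1)c1ccccc1.[I-] | starting material
5 | isopropylidenetriphenylphosphorane (not isolated) | CC(C)=P(c1ccccc1)(c1ccccc1)c1ccccc1 | intermediate
6 | methyl 4,6-O-[(R)-benzylidene]-3-deoxy-2-O-(4-methoxybenzyl)-3-C-(propan-2-ylidene)-α-D-arabino-hexopyranoside | CO[C@H]1O[C@@H]2CO[C@@H](c3ccccc3)O[C@H]2C(=C(C)C)[C@@H]1OCc1ccc(OC)cc1 | intermediate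
7 | methyl 3-deoxy-2-O-(4-methoxybenzyl)-3-C-(propan-2-ylidene)-α-D-arabino-hexopyranoside | CO[C@H]1O[C@H](CO)[C@@H](O)C(=C(C)C)[C@@H]1OCc1ccc(OC)cc1 | intermediate
8 | methyl 3-deoxy-3-C-isopropyl-2-O-(4-methoxybenzyl)-α-D-mannopyranoside | CO[C@H]1O[C@H](CO)[C@@H](O)[C@H](C(C)C)[C@@H]1OCc1ccc(OC)cc1 | intermediate
9 | methyl 3,6-dideoxy-6-iodo-3-C-isopropyl-2-O-(4-methoxybenzyl)-α-D-mannopyranoside | CO[C@H]1O[C@H](CI)[C@@H](O)[C@H](C(C)C)[C@@H]1OCc1ccc(OC)cc1 | intermediate
10 | methyl 3,6-dideoxy-6-iodo-3-C-isopropyl-2-O-(4-methoxybenzyl)-4-O-(triethylsilyl)-α-D-mannopyranoside | CO[C@H]1O[C@H](CI)[C@@H](O[Si](CC)(CC)CC)[C@H](C(C)C)[C@@H]1OCc1ccc(OC)cc1 | intermediate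
11 | methyl 3,6-dideoxy-3-C-isopropyl-2-O-(4-methoxybenzyl)-4-O-(triethylsilyl)-α-D-lyxo-hex-5-enopyranoside (manno configuration at s-C2 to s-C4) | CO[C@H]1OC(=C)[C@@H](O[Si](CC)(CC)CC)[C@H](C(C)C)[C@@H]1OCc1ccc(OC)cc1 | intermediate
12 | 3,6-dideoxy-3-C-isopropyl-2-O-(4-methoxybenzyl)-4-O-(triethylsilyl)-6-[(trifluoroacetoxy)mercurio]-D-lyxo-hexos-5-ulose, open-chain aldehyde (not isolated) | O=C[C@@H](OCc1ccc(OC)cc1)[C@@H](C(C)C)[C@H](O[Si](CC)(CC)CC)C(=O)C[Hg]OC(=O)C(F)(F)F | intermediate
13 | (2S,3R,4S,5S)-5-hydroxy-3-isopropyl-4-[(4-methoxybenzyl)oxy]-2-[(triethylsilyl)oxy]cyclohexan-1-one | COc1ccc(CO[C@@H]2[C@@H](O)CC(=O)[C@@H](O[Si](CC)(CC)CC)[C@@H]2C(C)C)cc1 | intermediate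
14 | (2S,3R,4S,5S)-3-isopropyl-4-[(4-methoxybenzyl)oxy]-5-[(methylsulfonyl)oxy]-2-[(triethylsilyl)oxy]cyclohexan-1-one (not isolated) | COc1ccc(CO[C@@H]2[C@@H](OS(C)(=O)=O)CC(=O)[C@@H](O[Si](CC)(CC)CC)[C@@H]2C(C)C)cc1 | intermediate
15 | (4R,5R,6S)-5-isopropyl-4-[(4-methoxybenzyl)oxy]-6-[(triethylsilyl)oxy]cyclohex-2-en-1-one | COc1ccc(CO[C@@H]2C=CC(=O)[C@@H](O[Si](CC)(CC)CC)[C@@H]2C(C)C)cc1 | intermediate
16 | formaldehyde | C=O | starting material
17 | (4R,5R,6S)-2-(hydroxymethyl)-5-isopropyl-4-[(4-methoxybenzyl)oxy]-6-[(triethylsilyl)oxy]cyclohex-2-en-1-one | COc1ccc(CO[C@@H]2C=C(CO)C(=O)[C@@H](O[Si](CC)(CC)CC)[C@@H]2C(C)C)cc1 | intermediate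
18 | (4R,5R,6S)-2-{[(tert-butyldiphenylsilyl)oxy]methyl}-5-isopropyl-4-[(4-methoxybenzyl)oxy]-6-[(triethylsilyl)oxy]cyclohex-2-en-1-one | COc1ccc(CO[C@@H]2C=C(CO[Si](c3ccccc3)(c3ccccc3)C(C)(C)C)C(=O)[C@@H](O[Si](CC)(CC)CC)[C@@H]2C(C)C)cc1 | intermediate
19 | (4R,5R,6S)-2-{[(tert-butyldiphenylsilyl)oxy]methyl}-4-hydroxy-5-isopropyl-6-[(triethylsilyl)oxy]cyclohex-2-en-1-one | O[C@@H]1C=C(CO[Si](c2ccccc2)(c2ccccc2)C(C)(C)C)C(=O)[C@@H](O[Si](CC)(CC)CC)[C@@H]1C(C)C | intermediate
20 | angelic acid, (Z)-2-methylbut-2-enoic acid | C/C=C(/C)C(=O)O | starting material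
21 | (Z)-2-methylbut-2-enoic 2,4,6-trichlorobenzoic anhydride (not isolated) | C/C=C(/C)C(=O)OC(=O)c1c(Cl)cc(Cl)cc1Cl | intermediate
22 | (4R,5R,6S)-2-{[(tert-butyldiphenylsilyl)oxy]methyl}-5-isopropyl-4-{[(Z)-2-methylbut-2-enoyl]oxy}-6-[(triethylsilyl)oxy]cyclohex-2-en-1-one | C/C=C(/C)C(=O)O[C@@H]1C=C(CO[Si](c2ccccc2)(c2ccccc2)C(C)(C)C)C(=O)[C@@H](O[Si](CC)(CC)CC)[C@@H]1C(C)C | intermediate
23 | (4R,5S,6S)-2-{[(tert-butyldiphenylsilyl)oxy]methyl}-6-hydroxy-5-isopropyl-4-{[(Z)-2-methylbut-2-enoyl]oxy}cyclohex-2-en-1-one | C/C=C(/C)C(=O)O[C@@H]1C=C(CO[Si](c2ccccc2)(c2ccccc2)C(C)(C)C)C(=O)[C@@H](O)[C@@H]1C(C)C | intermediate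
24 | (Z)-2-methylbut-2-en-1-ol | C/C=C(/C)CO | intermediate
25 | [(2S,3R)-2,3-dimethyloxiran-2-yl]methanol | OC[C@]1(C)O[C@@H]1C | intermediate
26 | (2R,3R)-2,3-dimethyloxirane-2-carboxylic acid | OC(=O)[C@]1(C)O[C@@H]1C | intermediate
27 | (2R,3R)-2,3-dimethyloxirane-2-carboxylic 2,4,6-trichlorobenzoic anhydride (not isolated) | Clc1cc(Cl)c(C(=O)OC(=O)[C@]2(C)O[C@@H]2C)c(Cl)c1 | intermediate
28 | (1S,2R,3R)-5-{[(tert-butyldiphenylsilyl)oxy]methyl}-2-isopropyl-3-{[(Z)-2-methylbut-2-enoyl]oxy}-6-oxocyclohex-4-en-1-yl (2R,3R)-2,3-dimethyloxirane-2-carboxylate | C/C=C(/C)C(=O)O[C@@H]1C=C(CO[Si](c2ccccc2)(c2ccccc2)C(C)(C)C)C(=O)[C@@H](OC(=O)[C@]2(C)O[C@@H]2C)[C@@H]1C(C)C | intermediate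
29 | (1S,2R,3R)-5-(hydroxymethyl)-2-isopropyl-3-{[(Z)-2-methylbut-2-enoyl]oxy}-6-oxocyclohex-4-en-1-yl (2R,3R)-2,3-dimethyloxirane-2-carboxylate | C/C=C(/C)C(=O)O[C@@H]1C=C(CO)C(=O)[C@@H](OC(=O)[C@]2(C)O[C@@H]2C)[C@@H]1C(C)C | target

**Step count**
Total: 20 steps. Longest linear sequence: 17 steps (1–15, 19, 20) from 1. The epoxy acid branch (steps 16–18) is 3 steps from angelic acid and joins at step 19.

**Steps most likely to fail**

Step 3. The basic, hindered ylide may enolise the α-alkoxy ketone faster than it olefinates it, so that ketone is returned (possibly epimerised at s-C2) and the tetrasubstituted alkene forms slowly. Fallback: setting out from 3, addition of i-PrMgCl premixed with anhydrous CeCl3 (THF, −78 °C), an organocerium addition that suppresses enolisation and reduction, would give the tertiary carbinol methyl 4,6-O-[(R)-benzylidene]-3-C-isopropyl-2-O-(4-methoxybenzyl)-α-D-altropyranoside F1, drawn as the epimer from equatorial attack. Syn-dehydration of this carbinol with Burgess reagent (toluene, 60 °C) should take the isopropyl methine hydrogen, the only β-hydrogen that can become syn-periplanar on a carbon without oxygen, and return to 6.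

Step 5. The tetrasubstituted alkene may be reduced so slowly that the iridium catalyst is deactivated by the diol, the double bond may migrate into the ring, or the primary 6-OH may compete as a ligand and erode face selectivity. Fallback: setting out from 6, with the acetal intact and no free hydroxyl, radical hydrogen-atom-transfer hydrogenation (Mn(dpm)3 cat., dpm = 2,2,6,6-tetramethylheptane-3,5-dionate; PhSiH3, t-BuOOH, i-PrOH, rt) operates under thermodynamic control. On the rigid trans-fused bicycle it should place isopropyl equatorial and give methyl 4,6-O-[(R)-benzylidene]-3-deoxy-3-C-isopropyl-2-O-(4-methoxybenzyl)-α-D-mannopyranoside F2. Acetal hydrolysis (AcOH/H2O, 50 °C) then rejoins the route at 8.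

Step 14. Acylation of the hindered C5–OH, cis to isopropyl, may be so slow at 80 °C that Z-to-E isomerisation to the tiglate or base-induced degradation of the γ-hydroxy enone takes over. Fallback: the angelate is built on the alcohol. Setting out from 19, esterification with 2-[bis(2,2,2-trifluoroethoxy)phosphoryl]propanoic acid (DCC, DMAP cat., CH2Cl2, 0 °C) would give (4R,5R,6S)-4-({2-[bis(2,2,2-trifluoroethoxy)phosphoryl]propanoyl}oxy)-2-{[(tert-butyldiphenylsilyl)oxy]methyl}-5-isopropyl-6-[(triethylsilyl)oxy]cyclohex-2-en-1-one F3, as both epimers at the phosphonate carbon. Z-selective Still–Gennari olefination with acetaldehyde (KN(SiMe3)2, 18-crown-6, THF, −78 °C), in which the phosphonate α-hydrogen is removed in preference to the ketone α-hydrogen, should then deliver 22.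

**Further compounds**
F1 | step 3 | methyl 4,6-O-[(R)-benzylidene]-3-C-isopropyl-2-O-(4-methoxybenzyl)-α-D-altropyranoside | CO[C@H]1O[C@@H]2CO[C@@H](c3ccccc3)O[C@H]2[C@](O)(C(C)C)[C@@H]1OCc1ccc(OC)cc1
F2 | step 5 | methyl 4,6-O-[(R)-benzylidene]-3-deoxy-3-C-isopropyl-2-O-(4-methoxybenzyl)-α-D-mannopyranoside | CO[C@H]1O[C@@H]2CO[C@@H](c3ccccc3)O[C@H]2[C@H](C(C)C)[C@@H]1OCc1ccc(OC)cc1
F3 | step 14 | (4R,5R,6S)-4-({2-[bis(2,2,2-trifluoroethoxy)phosphoryl]propanoyl}oxy)-2-{[(tert-butyldiphenylsilyl)oxy]methyl}-5-isopropyl-6-[(triethylsilyl)oxy]cyclohex-2-en-1-one | CC(C(=O)O[C@@H]1C=C(CO[Si](c2ccccc2)(c2ccccc2)C(C)(C)C)C(=O)[C@@H](O[Si](CC)(CC)CC)[C@@H]1C(C)C)P(=O)(OCC(F)(F)F)OCC(F)(F)F
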